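Everything rests on disconnecting ring B (the 3,4-dihydroxy ring) from the polyenyne between ring carbon C6 and alkyne carbon C7. Because the C4 oxygen of ring B lies 1,3 to C6 across the C5=C6 double bond, C6 is introduced as the carbonyl carbon of a vinylogous ester. The lithium acetylide of a C31 ring A polyenyne adds to the C6 ketone of an (S)-configured enediol acetonide (C12), and aqueous acid transposes the adduct (Stork–Danheiser type): one operation forms the C6–C7 bond, the C5=C6 enyne double bond and the C4 ketone and frees both secondary hydroxyls. A hydroxyl-directed reduction at C4 then gives the trans diol.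

Key step: step 10

Assumption: compounds 1, 7, 11 and 13 are taken as purchasable carotenoid building blocks; all polyene intermediates are handled under inert gas with exclusion of light.

**Ring B fragment (steps 1–4)**

Step 1
Reactants: 1 2,6,6-trimethylcyclohex-2-ene-1,4-dione (ketoisophorone)
Product: 2 rac-1,3,3-trimethyl-7-oxabicyclo[4.1.0]heptane-2,5-dione
Conditions: H2O2 (30% aq.), NaOH (cat.), MeOH, 0 °C
Reagents that add atoms: hydrogen peroxide, OO
Why: Weitz–Scheffer nucleophilic epoxidation, in which hydroperoxide adds in conjugate fashion to the electron-poor C2=C3 bond of the enedione and the enolate closes the oxirane; the racemic epoxide suffices because both stereocenters are erased in step 2.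

Step 2
Reactants: 2 rac-1,3,3-trimethyl-7-oxabicyclo[4.1.0]heptane-2,5-dione
Product: 4 3-hydroxy-2,6,6-trimethylcyclohex-2-ene-1,4-dione, via sodium enolate 3 (not isolated)
Conditions: NaOH (1.1 equiv), H2O/MeOH, N2, 0 °C to rt; then aq. HCl
Reagents that add atoms: none
Why: Base-induced isomerization of an α,β-epoxy ketone to a diosphenol, in which loss of the oxirane hydrogen that is α to the unhindered carbonyl opens the ring to a vinylogous carboxylate whose stability drives the reaction.

Step 3
Reactants: 4 3-hydroxy-2,6,6-trimethylcyclohex-2-ene-1,4-dione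
Product: 5 (4S)-3,4-dihydroxy-2,6,6-trimethylcyclohex-2-en-1-one
Conditions: RuCl(p-cymene)[(S,S)-TsDPEN] (cat.), HCO2H/Et3N azeotrope, CH2Cl2, rt
Reagents that add atoms: none
Why: Asymmetric transfer hydrogenation (Noyori type) of the ketone flanked by the enol carbon, the other carbonyl being deactivated as a vinylogous acid and shielded by the gem-dimethyl group; the (S,S)-ligand is expected to give the (4S)-carbinol by analogy with the model for sp2-flanked (aryl) ketones.

Step 4
Reactants: 5 (4S)-3,4-dihydroxy-2,6,6-trimethylcyclohex-2-en-1-one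
Product: 6 (7aS)-2,2,4,6,6-pentamethyl-7,7a-dihydro-1,3-benzodioxol-5(6H)-one
Conditions: 2,2-dimethoxypropane, pyridinium p-toluenesulfonate (cat.), acetone, rt
Reagents that add atoms: 2,2-dimethoxypropane, COC(C)(C)OC
Why: Acid-catalysed transketalization ties the secondary hydroxyl and the neighbouring enol oxygen into a dioxolane, which fixes the enol ether next to the stereocenter, leaves the hindered ketone free and does not touch the stereocenter.

**Ring A fragment (steps 5–6)**

Step 5
Reactants: 7 (4R,6R)-4-hydroxy-2,2,6-trimethylcyclohexan-1-one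
Product: 8 (4R,6R)-2,2,6-trimethyl-4-(triethylsilyloxy)cyclohexan-1-one
Conditions: Et3SiCl, imidazole, DMF, 0 °C to rt
Reagents that add atoms: chlorotriethylsilane, CC[Si](Cl)(CC)CC
Why: Standard silylation of a secondary alcohol; the triethylsilyl group is chosen to survive enolate formation and cross-coupling and to be lost in the aqueous acid of step 10.

Step 6
Reactants: 8 (4R,6R)-2,2,6-trimethyl-4-(triethylsilyloxy)cyclohexan-1-one
Product: 10 (4R)-2,6,6-trimethyl-4-(triethylsilyloxy)cyclohex-1-en-1-yl trifluoromethanesulfonate, via potassium enolate 9 (not isolated)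
Conditions: KN(SiMe3)2, THF, −78 °C; PhNTf2, −78 to 0 °C
Reagents that add atoms: N-phenylbis(trifluoromethanesulfonimide), O=S(=O)(N(c1ccccc1)S(=O)(=O)C(F)(F)F)C(F)(F)F
Why: Enol triflate formation, in which the single α-hydrogen of the ketone allows only one enolate, which is O-sulfonylated; the methyl-bearing stereocenter is erased and the silyloxy carbon, being γ to the carbonyl, is neither epimerized nor eliminated.

**Chain and C31 alkyne (steps 7–9)**

Step 7
Reactants: 11 (2E)-3-methylpent-2-en-4-yn-1-ol
Product: 12 [(2E)-3-methylpent-2-en-4-yn-1-yl]triphenylphosphonium bromide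
Conditions: PPh3·HBr, MeOH, rt, dark
Reagents that add atoms: triphenylphosphine hydrobromide, [PH+](c1ccccc1)(c1ccccc1)c1ccccc1.[Br-]
Why: Direct conversion of a primary allylic alcohol into the allylic phosphonium salt (substitution of the protonated alcohol by bromide and then by PPh3 at the unhindered primary carbon), which should keep the E double bond.

Step 8
Reactants: 12 [(2E)-3-methylpent-2-en-4-yn-1-yl]triphenylphosphonium bromide (2.2 equiv); 13 (2E,4E,6E)-2,7-dimethylocta-2,4,6-trienedial
Product: 16 (3E,5E,7E,9E,11E,13E,15E)-3,7,12,16-tetramethyloctadeca-3,5,7,9,11,13,15-heptaene-1,17-diyne, via phosphorus ylide 14 (not isolated), via C16 ynal 15 (not isolated)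
Conditions: NaOMe, MeOH/CH2Cl2, 0 °C to rt; then heptane, reflux, N2
Reagents that add atoms: none
Why: Twofold Wittig olefination of the symmetrical dialdehyde with the semi-stabilised allylic ylide builds the C22 heptaenediyne in one operation; the new disubstituted double bonds should form as E/Z mixtures, the hindered Z bonds are to be isomerized thermally, and the all-E isomer is to be secured by crystallization.

Step 9
Reactants: 10 (4R)-2,6,6-trimethyl-4-(triethylsilyloxy)cyclohex-1-en-1-yl trifluoromethanesulfonate; 16 C22 heptaenediyne (3 equiv)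
Product: 17 C31 polyenyne triethylsilyl ether (diyne 16 carrying the (4R)-2,6,6-trimethyl-4-(triethylsilyloxy)cyclohex-1-en-1-yl ring on C1, C18 remaining a terminal alkyne)
Conditions: Pd(PPh3)4 (cat.), CuI (cat.), i-Pr2NH, DMF, rt to 40 °C, degassed
Reagents that add atoms: none
Why: Sonogashira coupling (oxidative addition of zerovalent palladium into the vinyl C–OTf bond, transmetalation from the copper acetylide, reductive elimination); the excess of the symmetrical diyne limits twofold coupling, the surplus is to be recovered, and exclusion of oxygen suppresses alkyne homocoupling.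

**Fragment union and end game (steps 10–11)**

Step 10
Reactants: 17 C31 polyenyne triethylsilyl ether; 6 (7aS)-2,2,4,6,6-pentamethyl-7,7a-dihydro-1,3-benzodioxol-5(6H)-one (1.3 equiv)
Product: 20 (3S,3'R)-3,3'-dihydroxy-7,8,7',8'-tetradehydro-β,β-caroten-4-one (4-ketoalloxanthin), via lithium acetylide 18 (not isolated), via lithium alkoxide adduct 19 (not isolated)
Conditions: LiN(i-Pr)2 (1.05 equiv), THF, −78 °C; 6, −78 to 0 °C; then 1 M aq. H2SO4, THF, 0 °C to rt, dark
Reagents that add atoms: water, O
Why: LiN(i-Pr)2 removes the terminal alkyne hydrogen of 17, the most acidic C–H present, and the slim acetylide adds 1,2 to the only electrophilic site of 6, the non-enolisable C6 ketone, to give alkoxide 19 as a mixture of C6 epimers whose configuration is irrelevant. Aqueous acid then ionises the tertiary, allylic and propargylic C6–O bond with help from the enol ether oxygen on C4, water adds to the oxocarbenium carbon C4, and the dioxolane collapses with loss of acetone, so that the carbonyl appears at C4, the double bond settles at C5=C6 in conjugation with the alkyne, and the C3 hydroxyl is set free. The closest known reaction type is the Stork–Danheiser alkylative transposition of vinylogous esters, which is established for acetylides and enediol acetonides of this kind. No ring is closed and no new stereocenter remains in the product; the (3S) center comes unchanged from 6 because neither stage breaks the C3–O bond. The step needs 1,2-addition without deprotonation at C3, which the absence of excess base and the low kinetic acidity of that γ-hydrogen should secure, and a regiospecific transposition, which the position of the enol ether oxygen dictates. The same acid should cleave the triethylsilyl ether of ring A, so that 20 is obtained with both hydroxyl groups free.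

Step 11
Reactants: 20 (3S,3'R)-3,3'-dihydroxy-7,8,7',8'-tetradehydro-β,β-caroten-4-one
Product: 22 (3S,4S,3'R)-7,8,7',8'-tetradehydro-β,β-carotene-3,4,3'-triol ((3S,4S,3'R)-4-hydroxyalloxanthin), via alkoxyborohydride 21 (not isolated)
Conditions: Me4NBH(OAc)3, AcOH, MeCN/CH2Cl2, −20 °C; aq. potassium sodium tartrate/NaHCO3
Reagents that add atoms: none
Why: Hydroxyl-directed reduction (Evans–Saksena type), in which the C3 hydroxyl of ring B exchanges an acetate on boron and the tethered hydride is delivered to C4 from the face that carries the C3 oxygen, so that the new C4 hydroxyl is trans to it as in the (3S,4S) diol; the reagent does not reduce unactivated sites and the ring A hydroxyl has no carbonyl group within reach.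

**Compound list**

1 | 2,6,6-trimethylcyclohex-2-ene-1,4-dione (ketoisophorone) | CC1=CC(=O)CC(C)(C)C1=O | starting material
2 | rac-1,3,3-trimethyl-7-oxabicyclo[4.1.0]heptane-2,5-dione | CC12OC1C(=O)CC(C)(C)C2=O | intermediate
3 | sodium enolate of 4 (sodium 2,6,6-trimethyl-1,4-dioxocyclohex-2-en-3-olate) | CC1=C([O-])C(=O)CC(C)(C)C1=O.[Na+] | intermediate
4 | 3-hydroxy-2,6,6-trimethylcyclohex-2-ene-1,4-dione | CC1=C(O)C(=O)CC(C)(C)C1=O | intermediate
5 | (4S)-3,4-dihydroxy-2,6,6-trimethylcyclohex-2-en-1-one | CC1=C(O)[C@@H](O)CC(C)(C)C1=O | intermediate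
6 | (7aS)-2,2,4,6,6-pentamethyl-7,7a-dihydro-1,3-benzodioxol-5(6H)-one | CC1=C2OC(C)(C)O[C@H]2CC(C)(C)C1=O | intermediate
7 | (4R,6R)-4-hydroxy-2,2,6-trimethylcyclohexan-1-one | CC1(C)C[C@H](O)C[C@@H](C)C1=O | starting material
8 | (4R,6R)-2,2,6-trimethyl-4-(triethylsilyloxy)cyclohexan-1-one | CC1(C)C[C@H](O[Si](CC)(CC)CC)C[C@@H](C)C1=O | intermediate
9 | potassium enolate of 8 (potassium (4R)-2,6,6-trimethyl-4-(triethylsilyloxy)cyclohex-1-en-1-olate) | CC1=C([O-])C(C)(C)C[C@H](O[Si](CC)(CC)CC)C1.[K+] | intermediate
10 | (4R)-2,6,6-trimethyl-4-(triethylsilyloxy)cyclohex-1-en-1-yl trifluoromethanesulfonate | CC1=C(OS(=O)(=O)C(F)(F)F)C(C)(C)C[C@H](O[Si](CC)(CC)CC)C1 | intermediate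
11 | (2E)-3-methylpent-2-en-4-yn-1-ol | C#C/C(C)=C/CO | starting material
12 | [(2E)-3-methylpent-2-en-4-yn-1-yl]triphenylphosphonium bromide | C#C/C(C)=C/C[P+](c1ccccc1)(c1ccccc1)c1ccccc1.[Br-] | intermediate
13 | (2E,4E,6E)-2,7-dimethylocta-2,4,6-trienedial | O=C/C(C)=C/C=C/C=C(C)/C=O | starting material
14 | [(2E)-3-methylpent-2-en-4-yn-1-ylidene]triphenylphosphorane (ylide of 12) | C#C/C(C)=C/C=P(c1ccccc1)(c1ccccc1)c1ccccc1 | intermediate
15 | (2E,4E,6E,8E,10E)-2,7,11-trimethyltrideca-2,4,6,8,10-pentaen-12-ynal | C#C/C(C)=C/C=C/C(C)=C/C=C/C=C(C)/C=O | intermediate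
16 | (3E,5E,7E,9E,11E,13E,15E)-3,7,12,16-tetramethyloctadeca-3,5,7,9,11,13,15-heptaene-1,17-diyne | C#C/C(C)=C/C=C/C(C)=C/C=C/C=C(C)/C=C/C=C(\C)C#C | intermediate
17 | C31 polyenyne triethylsilyl ether (diyne 16 with the (4R)-2,6,6-trimethyl-4-(triethylsilyloxy)cyclohex-1-en-1-yl ring on C1) | CC1=C(C#C/C(C)=C/C=C/C(C)=C/C=C/C=C(C)/C=C/C=C(\C)C#C)C(C)(C)C[C@H](O[Si](CC)(CC)CC)C1 | intermediate
18 | lithium acetylide of 17 | CC1=C(C#C/C(C)=C/C=C/C(C)=C/C=C/C=C(C)/C=C/C=C(\C)C#[C-])C(C)(C)C[C@H](O[Si](CC)(CC)CC)C1.[Li+] | intermediate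
19 | lithium alkoxide adduct of 18 and 6 (tertiary propargylic alkoxide at ring B C6, acetonide and silyl ether intact, mixture of C6 epimers) | CC1=C(C#C/C(C)=C/C=C/C(C)=C/C=C/C=C(C)/C=C/C=C(\C)C#CC2([O-])C(C)=C3OC(C)(C)O[C@H]3CC2(C)C)C(C)(C)C[C@H](O[Si](CC)(CC)CC)C1.[Li+] | intermediate
20 | (3S,3'R)-3,3'-dihydroxy-7,8,7',8'-tetradehydro-β,β-caroten-4-one (4-ketoalloxanthin) | CC1=C(C#C/C(C)=C/C=C/C(C)=C/C=C/C=C(C)/C=C/C=C(\C)C#CC2=C(C)C(=O)[C@@H](O)CC2(C)C)C(C)(C)C[C@H](O)C1 | intermediate
21 | tetramethylammonium diacetoxy(hydrido)borate ester of the ring B C3 hydroxyl of 20 | CC1=C(C#C/C(C)=C/C=C/C(C)=C/C=C/C=C(C)/C=C/C=C(\C)C#CC2=C(C)C(=O)[C@@H](O[BH-](OC(C)=O)OC(C)=O)CC2(C)C)C(C)(C)C[C@H](O)C1.C[N+](C)(C)C | intermediate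
22 | (3S,4S,3'R)-7,8,7',8'-tetradehydro-β,β-carotene-3,4,3'-triol ((3S,4S,3'R)-4-hydroxyalloxanthin) | CC1=C(C#C/C(C)=C/C=C/C(C)=C/C=C/C=C(C)/C=C/C=C(\C)C#CC2=C(C)[C@H](O)[C@@H](O)CC2(C)C)C(C)(C)C[C@H](O)C1 | target

**Step count and risks**

Total step count: 11. Longest linear sequence: 6 steps (steps 1, 2, 3, 4, 10 and 11, from ketoisophorone 1).

Steps most likely to fail:

1. Step 10. The large polyenyl acetylide may add sluggishly to the hindered ketone or may be poorly soluble, deprotonation at C3 may erode the enantiopurity, and the heptaene may degrade or scramble its double bond geometry in the acid stage. The fallback performs the same alkynylation and transposition on the small enynol, before any polyene exists, and builds the chain afterwards by Wittig reactions. It sets out from 6, 10, 11 and 13 and comes back to the route at 20. Enynol 11 and ketone 6 are combined under EtMgBr (2 equiv) in THF and the mixture is treated with dilute H2SO4, which should give the C15 ketodiol (6S)-6-hydroxy-3-[(3E)-5-hydroxy-3-methylpent-3-en-1-yn-1-yl]-2,4,4-trimethylcyclohex-2-en-1-one F1. PPh3·HBr converts its primary allylic alcohol into the ring B phosphonium bromide F2. In parallel, triflate 10 is coupled with 11 (Pd(PPh3)4, CuI, i-Pr2NH) to the ring A C15 alcohol (2E)-3-methyl-5-[(4R)-2,6,6-trimethyl-4-(triethylsilyloxy)cyclohex-1-en-1-yl]pent-2-en-4-yn-1-ol F3. PPh3·HBr in MeOH turns F3 into the desilylated ring A phosphonium bromide F4, and Wittig reaction of F4 with an excess of dialdehyde 13 (NaOMe) gives the C25 hydroxy ynal F5. Wittig reaction of F5 with F2 (NaOMe, MeOH/CH2Cl2), followed by thermal isomerization of the hindered Z bond, returns to 20.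

2. Step 11. Hydride delivery through the five-membered transition state may be slow for a carbonyl deactivated by conjugation with the polyenyne, so that facial selectivity is poor, and the new allylic alcohol may ionise in acetic acid. The fallback gives up substrate-directed delivery in favour of separation and recycling. It sets out from 20 and comes back at 22. Reduction with NaBH4 (EtOH/CH2Cl2, 0 °C) should give 22 together with its C4 epimer, the cis diol (3S,4R,3'R)-4-hydroxyalloxanthin F6. The two are separated by preparative HPLC, and F6 is re-oxidized selectively at the allylic C4 carbinol with MnO2 to 20 and reduced again.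

3. Step 3. The enantioselectivity of the transfer hydrogenation on the enolised trione may be insufficient, or the reduction may be slow or attack the C=C bond. The fallback replaces catalyst control by enzymatic kinetic resolution. It sets out from 4 and comes back at 5. Hydrogenation of 4 (H2, Raney Ni, MeOH) gives racemic 3,4-dihydroxy-2,6,6-trimethylcyclohex-2-en-1-one F7. Lipase B from Candida antarctica with vinyl acetate is expected to acylate the (R)-alcohol to (1R)-2-hydroxy-3,5,5-trimethyl-4-oxocyclohex-2-en-1-yl acetate F8, leaving (S)-alcohol 5, which is separated and carried on.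

Further compounds
F1 | step 10 | (6S)-6-hydroxy-3-[(3E)-5-hydroxy-3-methylpent-3-en-1-yn-1-yl]-2,4,4-trimethylcyclohex-2-en-1-one | OC/C=C(\C)C#CC1=C(C)C(=O)[C@@H](O)CC1(C)C
F2 | step 10 | [(2E)-5-[(4S)-4-hydroxy-2,6,6-trimethyl-3-oxocyclohex-1-en-1-yl]-3-methylpent-2-en-4-yn-1-yl]triphenylphosphonium bromide | [Br-].c1ccccc1[P+](c1ccccc1)(c1ccccc1)C/C=C(\C)C#CC1=C(C)C(=O)[C@@H](O)CC1(C)C
F3 | step 10 | (2E)-3-methyl-5-[(4R)-2,6,6-trimethyl-4-(triethylsilyloxy)cyclohex-1-en-1-yl]pent-2-en-4-yn-1-ol | CC1=C(C#C/C(C)=C/CO)C(C)(C)C[C@H](O[Si](CC)(CC)CC)C1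
F4 | step 10 | [(2E)-5-[(4R)-4-hydroxy-2,6,6-trimethylcyclohex-1-en-1-yl]-3-methylpent-2-en-4-yn-1-yl]triphenylphosphonium bromide | CC1=C(C#C/C(C)=C/C[P+](c2ccccc2)(c2ccccc2)c2ccccc2)C(C)(C)C[C@H](O)C1.[Br-]
F5 | step 10 | (2E,4E,6E,8E,10E)-13-[(4R)-4-hydroxy-2,6,6-trimethylcyclohex-1-en-1-yl]-2,7,11-trimethyltrideca-2,4,6,8,10-pentaen-12-ynal | CC1=C(C#C/C(C)=C/C=C/C(C)=C/C=C/C=C(C)/C=O)C(C)(C)C[C@H](O)C1
F6 | step 11 | (3S,4R,3'R)-7,8,7',8'-tetradehydro-β,β-carotene-3,4,3'-triol (C4 epimer of 22) | CC1=C(C#C/C(C)=C/C=C/C(C)=C/C=C/C=C(C)/C=C/C=C(\C)C#CC2=C(C)[C@@H](O)[C@@H](O)CC2(C)C)C(C)(C)C[C@H](O)C1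
F7 | step 3 | rac-3,4-dihydroxy-2,6,6-trimethylcyclohex-2-en-1-one | CC1=C(O)C(O)CC(C)(C)C1=O
F8 | step 3 | (1R)-2-hydroxy-3,5,5-trimethyl-4-oxocyclohex-2-en-1-yl acetate | CC1=C(O)[C@H](OC(C)=O)CC(C)(C)C1=O
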